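**Strategy.** Ring B is closed last by forming the C4–C5 bond (C4 = ring carbon bearing the exocyclic methylene, C5 = carbinol fusion carbon) through an intramolecular Nozaki–Hiyama–Kishi addition of a 2-iodoalkene to the ring A ketone. The step exploits the allylic tertiary alcohol C5(OH)–C4(=CH2) of ring B and sets C5 by substrate control from the equatorial C1 bromide and C7 side chain. The precursor is a monocyclic 2,2,5-trisubstituted cyclohexanone already carrying the triene, the secondary bromide and the iodoalkene. Its C1/C10 pair comes from one enantioselective bromination/semipinacol ring expansion of a (Z)-alkenylcyclopentanol, and C7 from a rhodium-catalysed conjugate addition.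

Key step: step 11

Remark: eudesmane-type numbering is used. C1 = CHBr, C4 = C(=CH2), C5 = C–OH, C7 = CH bearing the side chain (C11 on C7 to terminal C16), C10 = C–CH3; ring A = C5–C6–C7–C8–C9–C10, ring B = C1–C2–C3–C4–C5–C10. Compounds 1, 4, 6, 11 and 15 are taken to be commercial.

Step 1
Reactants: 1 pent-4-yn-1-ol
Product: 2 4-iodopent-4-en-1-ol
Conditions: NaI, Me3SiCl, H2O, MeCN, rt
Reagents that add atoms: sodium iodide, [Na+].[I-] (iodine, delivered as HI formed in the flask)
Why: Markovnikov hydroiodination of the terminal alkyne by HI generated in the flask gives the 2-iodo-1-alkene that later serves as the C4 alkenyl donor; no stereocenter is formed.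

Step 2
Reactants: 2 4-iodopent-4-en-1-ol
Product: 3 4-iodopent-4-enal
Conditions: Dess–Martin periodinane, CH2Cl2, 0 °C to rt
Reagents that add atoms: none
Why: Dess–Martin oxidation of the primary alcohol stops at the aldehyde and leaves the iodoalkene untouched.

Step 3
Reactants: 3 4-iodopent-4-enal; 4 ethyl 2-[bis(2,2,2-trifluoroethoxy)phosphoryl]propanoate
Product: 5 ethyl (2Z)-6-iodo-2-methylhepta-2,6-dienoate
Conditions: KN(SiMe3)2, 18-crown-6, THF, −78 °C
Reagents that add atoms: none
Why: Still–Gennari olefination, in which the electron-poor bis(trifluoroethyl) phosphonate eliminates under kinetic control, should give the (Z)-trisubstituted enoate, the geometry that the later anti bromination/migration translates into the C1/C10 relative configuration.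

Step 4
Reactants: 5 ethyl (2Z)-6-iodo-2-methylhepta-2,6-dienoate; 6 1,4-dibromobutane
Product: 8 1-[(2Z)-6-iodohepta-2,6-dien-2-yl]cyclopentan-1-ol, via butane-1,4-diylbis(magnesium bromide) 7 (not isolated)
Conditions: Mg, THF, reflux (6 to 7); then 5, THF, −20 °C to rt; H2O
Reagents that add atoms: none
Why: Double Grignard addition of the 1,4-di-Grignard reagent to the ester (annulative cyclopentanol synthesis) builds the tertiary allylic alcohol without changing the alkene geometry, and alkenyl iodides do not exchange with alkylmagnesium halides at this temperature.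

Step 5
Reactants: 8 1-[(2Z)-6-iodohepta-2,6-dien-2-yl]cyclopentan-1-ol
Product: 9 (2R)-2-[(1R)-1-bromo-4-iodopent-4-en-1-yl]-2-methylcyclohexan-1-one
Conditions: N-bromosuccinimide, (DHQD)2PHAL (10 mol %), CHCl3/toluene, −40 °C
Reagents that add atoms: N-bromosuccinimide, O=C1CCC(=O)N1Br
Why: Catalytic enantioselective bromination/semipinacol rearrangement (bromonium-induced 1,2-alkyl shift with ring expansion) adds bromine to C1 and a ring CH2 to C10 anti across the (Z)-alkene, which fixes the C1/C10 relative configuration, while the cinchona catalyst chooses the alkene face and with it the absolute (1R,10R) sense (the pseudoenantiomeric (DHQ)2PHAL is the alternative if the sense of induction demands it).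

Step 6
Reactants: 9 (2R)-2-[(1R)-1-bromo-4-iodopent-4-en-1-yl]-2-methylcyclohexan-1-one
Product: 10 (6R)-6-[(1R)-1-bromo-4-iodopent-4-en-1-yl]-6-methylcyclohex-2-en-1-one
Conditions: IBX, 4-methoxypyridine N-oxide, DMSO, rt
Reagents that add atoms: none
Why: IBX dehydrogenation of the ketone is regiospecific because only C6 carries α-hydrogens, and it gives the enone needed to attach the C7 substituent without touching the stereocenters.

Step 7
Reactants: 11 but-2-yn-1-ol
Product: 12 (2Z)-3-(4,4,5,5-tetramethyl-1,3,2-dioxaborolan-2-yl)but-2-en-1-ol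
Conditions: B2pin2, CuCl (5 mol %), PCy3, NaOt-Bu (cat.), MeOH, toluene, rt
Reagents that add atoms: bis(pinacolato)diboron, CC1(C)OB(OC1(C)C)B1OC(C)(C)C(C)(C)O1
Why: Copper-catalysed formal hydroboration (syn borylcupration, then protonation by MeOH) of the propargylic alcohol should place boron on the carbon remote from the hydroxymethyl group and give the trisubstituted alkenylboronate with boron and CH2OH trans.

Step 8
Reactants: 10 (6R)-6-[(1R)-1-bromo-4-iodopent-4-en-1-yl]-6-methylcyclohex-2-en-1-one; 12 (2Z)-3-(4,4,5,5-tetramethyl-1,3,2-dioxaborolan-2-yl)but-2-en-1-ol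
Product: 13 (2R,5R)-2-[(1R)-1-bromo-4-iodopent-4-en-1-yl]-5-[(2E)-4-hydroxybut-2-en-2-yl]-2-methylcyclohexan-1-one
Conditions: [Rh(OH)(cod)]2 (3 mol %), (R)-BINAP (7 mol %), 1,4-dioxane/H2O (10:1), 40 °C
Reagents that add atoms: none
Why: Hayashi–Miyaura rhodium-catalysed asymmetric 1,4-addition should set C7 as R under control of the (R)-BINAP ligand (the remote quaternary C10 exerts little bias), with retention of the alkene geometry.

Step 9
Reactants: 13 (2R,5R)-2-[(1R)-1-bromo-4-iodopent-4-en-1-yl]-5-[(2E)-4-hydroxybut-2-en-2-yl]-2-methylcyclohexan-1-one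
Product: 14 (2E)-3-[(1R,4R)-4-[(1R)-1-bromo-4-iodopent-4-en-1-yl]-4-methyl-3-oxocyclohexyl]but-2-enal
Conditions: MnO2, CH2Cl2, rt
Reagents that add atoms: none
Why: MnO2 oxidises only the allylic primary alcohol to the (E)-enal under neutral conditions that should not isomerise the trisubstituted alkene.

Step 10
Reactants: 14 (2E)-3-[(1R,4R)-4-[(1R)-1-bromo-4-iodopent-4-en-1-yl]-4-methyl-3-oxocyclohexyl]but-2-enal; 15 diethyl (2-methylprop-2-en-1-yl)phosphonate
Product: 16 (2R,5R)-2-[(1R)-1-bromo-4-iodopent-4-en-1-yl]-2-methyl-5-[(2E,4E)-6-methylhepta-2,4,6-trien-2-yl]cyclohexan-1-one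
Conditions: 15, n-BuLi, THF, −78 °C; then 14, −78 °C to rt
Reagents that add atoms: none
Why: Horner–Wadsworth–Emmons olefination with the lithiated allylic phosphonate (α-attack, then elimination) should react at the aldehyde in preference to the hindered α-quaternary ketone and give the (E)-configured C13=C14 bond, completing the triene.

Step 11
Reactants: 16 (2R,5R)-2-[(1R)-1-bromo-4-iodopent-4-en-1-yl]-2-methyl-5-[(2E,4E)-6-methylhepta-2,4,6-trien-2-yl]cyclohexan-1-one
Product: 18 (1R,4aR,6R,8aR)-1-bromo-8a-methyl-4-methylidene-6-[(2E,4E)-6-methylhepta-2,4,6-trien-2-yl]decahydronaphthalen-4a-ol (the target), via alkenylchromium dichloride 17 (not isolated)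
Conditions: CrCl2 (6 equiv), NiCl2 (2 mol %), DMSO/THF, rt; then H2O
Reagents that add atoms: none
Why: Zerovalent nickel (formed from NiCl2 and CrCl2) inserts into the C4–I bond, transmetalation to trivalent chromium gives alkenylchromium 17, and this adds to the C5 ketone (Nozaki–Hiyama–Kishi reaction; closest known type: intramolecular alkenyl halide/ketone cyclisations to exo-methylene tertiary carbinols). Ring B closes by 6-exo attack on the carbonyl carbon through a chair-like transition state. The new stereocenter C5 is set by the substrate: ring A keeps the C7 trienyl group equatorial, which places the C10 methyl axial and the C1 arm equatorial, and only the transition state leading to the trans-fused system lets the C1 bromide sit equatorial on the forming ring, whereas the two cis-fused alternatives suffer a syn-diaxial C1–Br/C5–O or C7-substituent/C5–O interaction. The step needs chemoselectivity for the alkenyl iodide over the secondary neopentyl bromide and the triene, which the preference of zerovalent nickel for sp2 C–I bonds and the inertness of unactivated alkyl bromides and alkenes towards CrCl2 should secure. It also needs carbonyl addition to outrun protodemetalation, which the six-membered intramolecular delivery favours.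

**Compound list**

1 | pent-4-yn-1-ol | C#CCCCO | starting material
2 | 4-iodopent-4-en-1-ol | C=C(I)CCCO | intermediate
3 | 4-iodopent-4-enal | C=C(I)CCC=O | intermediate
4 | ethyl 2-[bis(2,2,2-trifluoroethoxy)phosphoryl]propanoate | CCOC(=O)C(C)P(=O)(OCC(F)(F)F)OCC(F)(F)F | starting material
5 | ethyl (2Z)-6-iodo-2-methylhepta-2,6-dienoate | CCOC(=O)/C(C)=C\CCC(I)=C | intermediate
6 | 1,4-dibromobutane | BrCCCCBr | starting material
7 | butane-1,4-diylbis(magnesium bromide) | Br[Mg]CCCC[Mg]Br | intermediate
8 | 1-[(2Z)-6-iodohepta-2,6-dien-2-yl]cyclopentan-1-ol | OC1(CCCC1)/C(C)=C\CCC(I)=C | intermediate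
9 | (2R)-2-[(1R)-1-bromo-4-iodopent-4-en-1-yl]-2-methylcyclohexan-1-one | O=C1CCCC[C@@]1(C)[C@H](Br)CCC(I)=C | intermediate
10 | (6R)-6-[(1R)-1-bromo-4-iodopent-4-en-1-yl]-6-methylcyclohex-2-en-1-one | O=C1C=CCC[C@@]1(C)[C@H](Br)CCC(I)=C | intermediate
11 | but-2-yn-1-ol | CC#CCO | starting material
12 | (2Z)-3-(4,4,5,5-tetramethyl-1,3,2-dioxaborolan-2-yl)but-2-en-1-ol | C/C(=C\CO)B1OC(C)(C)C(C)(C)O1 | intermediate
13 | (2R,5R)-2-[(1R)-1-bromo-4-iodopent-4-en-1-yl]-5-[(2E)-4-hydroxybut-2-en-2-yl]-2-methylcyclohexan-1-one | O=C1C[C@H](/C(C)=C/CO)CC[C@@]1(C)[C@H](Br)CCC(I)=C | intermediate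
14 | (2E)-3-[(1R,4R)-4-[(1R)-1-bromo-4-iodopent-4-en-1-yl]-4-methyl-3-oxocyclohexyl]but-2-enal | O=C1C[C@H](/C(C)=C/C=O)CC[C@@]1(C)[C@H](Br)CCC(I)=C | intermediate
15 | diethyl (2-methylprop-2-en-1-yl)phosphonate | CCOP(=O)(OCC)CC(C)=C | starting material
16 | (2R,5R)-2-[(1R)-1-bromo-4-iodopent-4-en-1-yl]-2-methyl-5-[(2E,4E)-6-methylhepta-2,4,6-trien-2-yl]cyclohexan-1-one | O=C1C[C@H](/C(C)=C/C=C/C(C)=C)CC[C@@]1(C)[C@H](Br)CCC(I)=C | intermediate
17 | alkenylchromium dichloride formed from 16 at C4 (chromium in place of iodine) | O=C1C[C@H](/C(C)=C/C=C/C(C)=C)CC[C@@]1(C)[C@H](Br)CCC(=C)[Cr](Cl)Cl | intermediate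
18 | (1R,4aR,6R,8aR)-1-bromo-8a-methyl-4-methylidene-6-[(2E,4E)-6-methylhepta-2,4,6-trien-2-yl]decahydronaphthalen-4a-ol | C=C(C)/C=C/C=C(\C)[C@@H]1CC[C@@]2(C)[C@H](Br)CCC(=C)[C@]2(O)C1 | target

**Step count and risks**

Total step count: 11. Longest linear sequence: 10 steps (steps 1–6 and 8–11); step 7 is a one-step side branch.

The three steps most likely to fail:

Step 5. The bromine transfer may proceed with poor discrimination of the alkene faces, or through an uncatalysed background pathway, so that 9 would form with low enantiomeric purity. Fallback: starting from 8, the rearrangement is run with N-bromosuccinimide alone, which should give racemic material, that is 9 together with its enantiomer (2S)-2-[(1S)-1-bromo-4-iodopent-4-en-1-yl]-2-methylcyclohexan-1-one F1. IBX as in step 6 then gives 10 together with (6S)-6-[(1S)-1-bromo-4-iodopent-4-en-1-yl]-6-methylcyclohex-2-en-1-one F2. The rhodium/(R)-BINAP addition of step 8, which sets C7 under catalyst control, turns the two enantiomers into diastereomers, 13 and (2S,5R)-2-[(1S)-1-bromo-4-iodopent-4-en-1-yl]-5-[(2E)-4-hydroxybut-2-en-2-yl]-2-methylcyclohexan-1-one F3. These are separated by chromatography and the route is rejoined at 13.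

Step 8. Transfer of the α-branched, hydroxy-bearing alkenyl group from boron to rhodium may be too slow, so that protodeboronation consumes 12 before conjugate addition. Fallback: starting from 10, the small and well-behaved potassium isopropenyltrifluoroborate is added under the same rhodium/(R)-BINAP control to give (2R,5R)-2-[(1R)-1-bromo-4-iodopent-4-en-1-yl]-2-methyl-5-(prop-1-en-2-yl)cyclohexan-1-one F4. The enal is then built by cross-metathesis of the isopropenyl group with crotonaldehyde (second-generation Hoveyda–Grubbs catalyst, CH2Cl2, 40 °C), which returns to the route at 14.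

Step 11. The alkenylchromium may add to the two faces of the C5 ketone with poor selectivity, giving the cis-fused epimer alongside the trans-fused product. Fallback: starting from 16, the cyclisation is run as in step 11 and the mixture of 18 and its C5 epimer (1R,4aS,6R,8aR)-1-bromo-8a-methyl-4-methylidene-6-[(2E,4E)-6-methylhepta-2,4,6-trien-2-yl]decahydronaphthalen-4a-ol F5 is not separated but converged. SOCl2/pyridine (Et2O, −40 °C, allylic transposition) should give the primary allylic chloride with a C4=C5 double bond, (4R,4aR,7R)-4-bromo-1-(chloromethyl)-4a-methyl-7-[(2E,4E)-6-methylhepta-2,4,6-trien-2-yl]-2,3,4,4a,5,6,7,8-octahydronaphthalene F6. NaSePh converts it into (4R,4aR,7R)-4-bromo-4a-methyl-7-[(2E,4E)-6-methylhepta-2,4,6-trien-2-yl]-1-[(phenylselanyl)methyl]-2,3,4,4a,5,6,7,8-octahydronaphthalene F7. Oxidation with H2O2/pyridine then triggers a [2,3]-sigmatropic shift that should deliver oxygen to C5 from the face opposite the axial C10 methyl group and, after hydrolysis, return to the route at 18.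

**Further compounds**

F1 | step 5 | (2S)-2-[(1S)-1-bromo-4-iodopent-4-en-1-yl]-2-methylcyclohexan-1-one | O=C1CCCC[C@]1(C)[C@@H](Br)CCC(I)=C
F2 | step 5 | (6S)-6-[(1S)-1-bromo-4-iodopent-4-en-1-yl]-6-methylcyclohex-2-en-1-one | O=C1C=CCC[C@]1(C)[C@@H](Br)CCC(I)=C
F3 | step 5 | (2S,5R)-2-[(1S)-1-bromo-4-iodopent-4-en-1-yl]-5-[(2E)-4-hydroxybut-2-en-2-yl]-2-methylcyclohexan-1-one | O=C1C[C@H](/C(C)=C/CO)CC[C@]1(C)[C@@H](Br)CCC(I)=C
F4 | step 8 | (2R,5R)-2-[(1R)-1-bromo-4-iodopent-4-en-1-yl]-2-methyl-5-(prop-1-en-2-yl)cyclohexan-1-one | O=C1C[C@H](C(C)=C)CC[C@@]1(C)[C@H](Br)CCC(I)=C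
F5 | step 11 | (1R,4aS,6R,8aR)-1-bromo-8a-methyl-4-methylidene-6-[(2E,4E)-6-methylhepta-2,4,6-trien-2-yl]decahydronaphthalen-4a-ol | C=C(C)/C=C/C=C(\C)[C@@H]1CC[C@@]2(C)[C@H](Br)CCC(=C)[C@@]2(O)C1
F6 | step 11 | (4R,4aR,7R)-4-bromo-1-(chloromethyl)-4a-methyl-7-[(2E,4E)-6-methylhepta-2,4,6-trien-2-yl]-2,3,4,4a,5,6,7,8-octahydronaphthalene | C=C(C)/C=C/C=C(\C)[C@@H]1CC[C@@]2(C)[C@H](Br)CCC(CCl)=C2C1
F7 | step 11 | (4R,4aR,7R)-4-bromo-4a-methyl-7-[(2E,4E)-6-methylhepta-2,4,6-trien-2-yl]-1-[(phenylselanyl)methyl]-2,3,4,4a,5,6,7,8-octahydronaphthalene | C=C(C)/C=C/C=C(\C)[C@@H]1CC[C@@]2(C)[C@H](Br)CCC(C[Se]c3ccccc3)=C2C1
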